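(The data are calculated from invented constants, noise included.)

The green run cannot have stopped for lack of left-handed substrate: its left-handed product stands near 19.0% while 36% of the charge is still that substrate. Nor can product formation have used up the partner, if each product takes one partner: 2 equiv covers both substrates. Something else stops the green run, and the readings do not say what.

| flask | left-handed substrate | right-handed substrate | partner | free catalyst | racemization catalyst | remark | time |
|---|---|---|---|---|---|---|---|
| violet | 0.10 M | 0.10 M | 2 equiv | 0.34 mol% | 0.11 mol% | run made earlier |  |
| green | 0.10 M | 0.10 M | 2 equiv | 1.4 mol% | 0.11 mol% | run made earlier |  |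
| grey | 0.10 M | 0.10 M | 2 equiv | 0.69 mol% | 0.17 mol% | run made earlier |  |
| flask | 0.10 M | 0.10 M | 2.00 equiv | 0.69 mol% | 0.11 mol% |  | 8.0 h |

| run | time / h | left-handed substrate / % | right-handed substrate / % | left-handed product / % |
|---|---|---|---|---|
| violet | 0.833 | 48 | 48 | 6 |
| violet | 1.33 | 47 | 49 | 5 |
| violet | 2.00 | 46 | 49 | 5 |
| violet | 2.50 | 48 | 47 | 6 |
| violet | 4.00 | 46 | 51 | 7 |
| violet | 6.00 | 45 | 48 | 6 |
| violet | 10.0 | 45 | 48 | 6 |
| green | 0.500 | 40 | 47 | 9 |
| green | 1.33 | 36 | 45 | 17 |
| green | 2.50 | 36 | 44 | 19 |
| green | 4.00 | 39 | 41 | 17 |
| green | 6.00 | 39 | 40 | 21 |
| green | 8.00 | 41 | 41 | 19 |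
| green | 10.0 | 36 | 40 | 17 |
| grey | 0.833 | 43 | 46 | 8 |
| grey | 1.33 | 42 | 46 | 8 |
| grey | 2.50 | 42 | 48 | 13 |
| grey | 5.00 | 42 | 45 | 12 |
| grey | 10.0 | 42 | 44 | 15 |

(scatter of a reading: 1.5 percentage points)

- free catalyst is single-handed; left-handed substrate and right-handed substrate are mirror images of each other, charged as a racemate, each of them at the stated concentration
- the numbers in the tables scatter by 1.5 percentage points (one standard deviation)
- an excess is below zero if the other one leads

* part of the left-handed substrate and right-handed substrate charged together that has reacted at 8.0 h
* excess of left-handed product over right-handed product in the product at 8.0 h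
* excess of right-handed substrate over left-handed substrate among what is left of the two at 8.0 h

We follow the run in slow motion. In the first instants of the green run, free catalyst favours one hand: at 0.500 h we read 40% of left-handed substrate, less than the 47% of right-handed substrate, with 9% of left-handed product.

Then the left-handed product stands still in the violet and green runs. The late readings average 6.33% in the violet run and 19.0% in the green run, and both runs carry the flask's 0.11 mol% of racemization catalyst. The loading of free catalyst differs by a factor of 4.12, the plateau by less, a factor of 3.00. We join these two ends: the logarithm of the plateau ratio over that of the loading ratio is the plateau exponent, n = 0.776.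

The late readings of the green run put the substrate gap at an average of 1.7 percentage points, as expected of a racemization catalyst.

For the flask, n gives 11.0% of left-handed product. Right-handed product hides in the scatter of the balance, so we expect slightly more reacted than that, and a small excess of right-handed substrate among what is left, eS.

The forecast says 12% reacted, an excess of left-handed product in the product, eP, of 85%, and eS 2%, holding that “The plateau scales with catalyst loading”.

The flask gives 13.2% reacted, eP 86.8% and eS 2.26%.

    partner + free catalyst + right-handed substrate → free catalyst + right-handed product (k = 0.0870 M⁻² s⁻¹)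
    partner + free catalyst + left-handed substrate → free catalyst + left-handed product (k = 1.30 M⁻² s⁻¹)
    2 partner → homo dimer (k = 0.00520 M⁻¹ s⁻¹)
    left-handed substrate + racemization catalyst ⇌ right-handed substrate + racemization catalyst, rate k4*[racemization catalyst]*[left-handed substrate] forward; the back reaction follows from the equilibrium constant (k = 2.40 M⁻¹ s⁻¹)
    racemization catalyst → spent catalyst (k = 1.40 × 10⁻⁴ s⁻¹)
    partner → decomposition product (k = 9.10 × 10⁻⁸ s⁻¹)

The flask holds 12.3% of left-handed product, against our 11.0%. Its free catalyst stands at 100% of charge, while partner, the limiting reagent, is down to 0.39% of its charge, less than the 85% of left-handed substrate remaining. Homo dimer stands at 0.0864 M. At the start, partner went into homo dimer 23 times as fast as into left-handed product. For the neighbouring flask with 0.17 mol% of free catalyst, n and the violet plateau give 3.70% of left-handed product, and that flask holds 3.93%.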